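**Plan**
- Numbering used: C7 is the carbinol carbon on the 3,4,5-trimethoxyphenyl ring (ring A); C8 is the methyl-bearing carbon whose oxygen is bound to C4' of the 4-allyl-2,6-dimethoxyphenyl ring (ring B); C9 is the methyl group.
- Retrosynthesis cuts C7–C8 first (aldehyde plus α-aryloxyethyl radical), then the bond from C8 to a traceless carboxyl handle, then the C8–O4' ether bond.
- Forward: no ring is formed. The ether is made first, the acid is turned into a redox-active ester, and the chain is joined at C7–C8 in the last step with loss of CO2.
- Enabling feature: the O4' ether oxygen on C8 stabilises a planar radical at C8, so a racemic acid is sufficient, and C7 comes from an aromatic aldehyde that cannot enolise.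
- Stereochemistry: both centres (7S,8R, erythro) are set in the key step by a chiral ligand on chromium; nothing is taken from the chiral pool.

Key step: step 3

The enantiomer of the carbazole-bis(oxazoline) ligand is chosen to lead to the (7S,8R) product.

**Step 1**
Reactants: 1 4-allyl-2,6-dimethoxyphenol; 2 rac-2-bromopropanoic acid
Product: 3 rac-2-(4-allyl-2,6-dimethoxyphenoxy)propanoic acid
Conditions: NaH (2.2 equiv), THF, 0 °C → 65 °C; then 1 M HCl
Reagents that add atoms: none
Why: Williamson ether synthesis, SN2 displacement of bromide in the sodium carboxylate by the sodium phenoxide; the racemic centre is acceptable because it is erased at the radical stage of step 3.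

**Step 2**
Reactants: 3 rac-2-(4-allyl-2,6-dimethoxyphenoxy)propanoic acid
Product: 4 rac-1,3-dioxoisoindolin-2-yl 2-(4-allyl-2,6-dimethoxyphenoxy)propanoate
Conditions: N-hydroxyphthalimide (1.1 equiv), DIC (1.1 equiv), DMAP (5 mol%), CH2Cl2, 0 °C → rt
Reagents that add atoms: N-hydroxyphthalimide, O=C1c2ccccc2C(=O)N1O
Why: Steglich-type esterification through the O-acylisourea should give the N-acyloxyphthalimide (redox-active ester) under neutral conditions that leave the allyl group and the aryl ethers untouched.

**Step 3**
Reactants: 4 rac-1,3-dioxoisoindolin-2-yl 2-(4-allyl-2,6-dimethoxyphenoxy)propanoate; 5 3,4,5-trimethoxybenzaldehyde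
Product: 7 (1S,2R)-2-(4-allyl-2,6-dimethoxyphenoxy)-1-(3,4,5-trimethoxyphenyl)propan-1-ol, via trimethylsilyl ether 6 (not isolated)
Conditions: CrCl2 (10 mol%), the appropriate enantiomer of carbazole-1,8-bis(4-isopropyloxazoline) ligand L* (12 mol%), i-Pr2NEt (20 mol%), Mn powder (3 equiv), TMSCl (2.5 equiv), THF, rt; then K2CO3 (cat.), MeOH, rt
Reagents that add atoms: chlorotrimethylsilane, C[Si](C)(C)Cl (its silyl group is carried only by 6)
Why: Proposed new method: the ligated Cr(II) should reduce the redox-active ester 4 by single-electron transfer, CO2 and phthalimide anion are lost, and the planar α-aryloxy radical at C8 (stabilised by the lone pair of the aryl ether oxygen) is trapped by a second Cr(II) as an α-aryloxyalkyl–Cr(III) species that adds to the Cr-bound aldehyde 5, after which TMSCl frees the metal from the alkoxide as silyl ether 6 and Mn returns Cr(III) to Cr(II). The closest known reaction types are the Cr(II)-mediated Nozaki–Hiyama–Kishi-type addition of radicals from α-oxygenated redox-active esters to aldehydes (without stereocontrol) and the ligand-controlled catalytic asymmetric Nozaki–Hiyama–Kishi reaction; the combination of the two on an α-aryloxy radical with control of both centres is the new part. No ring is closed. The step is stereoconvergent because both enantiomers of 4 give the same radical and the weak Cr–C8 bond should homolyse reversibly, so the two Cr–C8 epimers equilibrate and the addition decides (Curtin–Hammett); C7 is set by the chiral ligand, which leaves one face of the coordinated aldehyde open, and C8 follows from the four-centre Cr–C8···C7=O transition state in which the bulky 2,6-dimethoxyaryloxy group lies anti to the Cr-bound carbonyl oxygen (outside the ligand sphere, C–O dipoles opposed), the methyl group anti to the trimethoxyphenyl ring and H inside, an arrangement that leads to the erythro (7S,8R)/(7R,8S) pair. The step needs chemoselectivity for radical capture over pinacol coupling of 5 and over addition to the allyl group: the electron-rich aldehyde is reduced to a ketyl only slowly, the unactivated terminal alkene is a poor acceptor for a nucleophilic α-oxy radical compared with trapping by Cr(II), and alkyl–Cr(III) species add to aldehydes in the presence of ethers and do not undergo β-hydride elimination.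

**Compound list**
1 | 4-allyl-2,6-dimethoxyphenol (methoxyeugenol) | C=CCc1cc(OC)c(O)c(OC)c1 | starting material
2 | 2-bromopropanoic acid (racemic) | CC(Br)C(=O)O | starting material
3 | 2-(4-allyl-2,6-dimethoxyphenoxy)propanoic acid (racemic) | C=CCc1cc(OC)c(OC(C)C(=O)O)c(OC)c1 | intermediate
4 | 1,3-dioxoisoindolin-2-yl 2-(4-allyl-2,6-dimethoxyphenoxy)propanoate (racemic N-acyloxyphthalimide ester) | C=CCc1cc(OC)c(OC(C)C(=O)ON2C(=O)c3ccccc3C2=O)c(OC)c1 | intermediate
5 | 3,4,5-trimethoxybenzaldehyde | COc1cc(C=O)cc(OC)c1OC | starting material
6 | trimethylsilyl ether of 7, [(1S,2R)-2-(4-allyl-2,6-dimethoxyphenoxy)-1-(3,4,5-trimethoxyphenyl)propoxy]trimethylsilane | C=CCc1cc(OC)c(O[C@H](C)[C@@H](O[Si](C)(C)C)c2cc(OC)c(OC)c(OC)c2)c(OC)c1 | intermediate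
7 | (1S,2R)-2-(4-allyl-2,6-dimethoxyphenoxy)-1-(3,4,5-trimethoxyphenyl)propan-1-ol | C=CCc1cc(OC)c(O[C@H](C)[C@@H](O)c2cc(OC)c(OC)c(OC)c2)c(OC)c1 | target

**Total step count:** 3. **Longest linear sequence:** 3 (steps 1–3 from 1; aldehyde 5 enters in step 3).

**Steps most likely to fail**

Step 3 (Proposed new method). What may go wrong: the ligand may fail to differentiate the two faces of the bound aldehyde or the two configurations of the Cr–C8 bond, so that the enantiomeric or diastereomeric purity is low. Reductive pinacol coupling of the aldehyde or protonation of the alkylchromium species may also consume the partners. The fallback uses known chemistry and sets the centres one after the other; it sets out from 1 and comes back to the route at 7.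
- Mitsunobu reaction of 1 with ethyl (S)-lactate (PPh3, DIAD, THF) should give, with inversion, ethyl (R)-2-(4-allyl-2,6-dimethoxyphenoxy)propanoate F1.
- MeNH(OMe)·HCl and i-PrMgCl in THF at −20 °C should convert it into the Weinreb amide (R)-2-(4-allyl-2,6-dimethoxyphenoxy)-N-methoxy-N-methylpropanamide F2.
- Addition of 3,4,5-trimethoxyphenylmagnesium bromide (THF, 0 °C) should give (R)-2-(4-allyl-2,6-dimethoxyphenoxy)-1-(3,4,5-trimethoxyphenyl)propan-1-one F3.
- Chelation-controlled reduction with Zn(BH4)2 (Et2O, 0 °C) delivers hydride to the carbonyl face on the side of the C8 hydrogen within the five-membered zinc chelate and should give the erythro alcohol 7.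
- This fallback joins the halves at the C7–aryl bond instead of C7–C8.

Step 1. What may go wrong: SN2 attack of the hindered 2,6-dimethoxyphenoxide at the secondary carbon may be slow, and E2 loss of HBr from 2 to acrylate may take over. The fallback sets out from 1 and comes back at 3.
- Mitsunobu reaction of 1 with racemic ethyl lactate (PPh3, DIAD, THF), which activates the alcohol instead of displacing a halide, should give racemic ethyl 2-(4-allyl-2,6-dimethoxyphenoxy)propanoate F4.
- Saponification (LiOH, THF/H2O, then acid) returns 3.

Step 2. What may go wrong: O→N acyl migration in the O-acylisourea may give the N-acylurea, and the activated ester may hydrolyse during isolation. The fallback changes the radical precursor; it sets out from 1 and comes back at 7.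
- Copper-mediated O-vinylation of 1 (Cu(OAc)2, pyridine, 2,4,6-trivinylcyclotriboroxane–pyridine complex, CH2Cl2, air) should give the aryl vinyl ether 5-allyl-1,3-dimethoxy-2-(vinyloxy)benzene F5.
- Markovnikov addition of dry HCl (Et2O, −20 °C) should give the racemic α-chloro ether 5-allyl-2-(1-chloroethoxy)-1,3-dimethoxybenzene F6.
- F6 is used crude in place of 4 under the conditions of step 3: halogen abstraction by Cr(II) generates the same α-aryloxy radical, and the sequence ends at 7.

**Further compounds**
F1 | step 3 | ethyl (R)-2-(4-allyl-2,6-dimethoxyphenoxy)propanoate | C=CCc1cc(OC)c(O[C@H](C)C(=O)OCC)c(OC)c1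
F2 | step 3 | (R)-2-(4-allyl-2,6-dimethoxyphenoxy)-N-methoxy-N-methylpropanamide | C=CCc1cc(OC)c(O[C@H](C)C(=O)N(C)OC)c(OC)c1
F3 | step 3 | (R)-2-(4-allyl-2,6-dimethoxyphenoxy)-1-(3,4,5-trimethoxyphenyl)propan-1-one | C=CCc1cc(OC)c(O[C@H](C)C(=O)c2cc(OC)c(OC)c(OC)c2)c(OC)c1
F4 | step 1 | ethyl 2-(4-allyl-2,6-dimethoxyphenoxy)propanoate (racemic) | C=CCc1cc(OC)c(OC(C)C(=O)OCC)c(OC)c1
F5 | step 2 | 5-allyl-1,3-dimethoxy-2-(vinyloxy)benzene | C=CCc1cc(OC)c(OC=C)c(OC)c1
F6 | step 2 | 5-allyl-2-(1-chloroethoxy)-1,3-dimethoxybenzene (racemic) | C=CCc1cc(OC)c(OC(C)Cl)c(OC)c1
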